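**Retrosynthetic overview**
- Feature: the pyran is fused to ring A along C4a–C8a. O1 sits on C8a and the vinylic C4 sits on C4a, the carbon ortho to the C5 methoxy. A methoxy-polarised C4a≡C8a aryne delivers this O,C pattern from an enal.
- Last disconnection: the O7 MOM ether and the dimethyl ketal on the ring-B-side carbonyl, both removed by one acid hydrolysis.
- Key disconnection: O1–C8a, C4–C4a and O1–C2, leading back to 3-methylbut-2-enal and an o-silylaryl triflate that already carries the whole protected acyl chain.
- Triflate: the C6–acyl bond comes from lithiation between OMe and OMOM and acylation with a ketal ester made from 4-hydroxyphenylglyoxylic acid and prenyl bromide. The C8a–Si bond comes from retro-Brook migration on a Dakin-derived bromophenol made from 5-bromovanillin.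
- Ring order: rings A and B are bought, and the pyran is the only ring formed, in step 10.

Key step: step 10

Assumption: the ortho-hydroxy 1,2-diketone is taken to rest in the open, hydrogen-bonded form drawn for the target. Its cyclic hemiketal tautomer would interconvert with it and needs no separate step.

**Step 1**
Reactants: 1 5-bromovanillin (3-bromo-4-hydroxy-5-methoxybenzaldehyde)
Product: 2 2-bromo-6-methoxybenzene-1,4-diol
Conditions: 30% aq H2O2, NaOH, THF/H2O, 0 °C to rt, N2; then 1 M HCl
Reagents that add atoms: hydrogen peroxide, OO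
Why: Dakin oxidation, in which hydroperoxide adds to the aldehyde of a para-hydroxybenzaldehyde, the electron-rich aryl group migrates to oxygen and the formate is saponified in the flask, while exclusion of air and the acidic quench keep the hydroquinone from oxidising to the quinone.

**Step 2**
Reactants: 2 2-bromo-6-methoxybenzene-1,4-diol
Product: 3 2-bromo-6-methoxy-4-(methoxymethoxy)phenol
Conditions: MOMCl (1.0 equiv), i-Pr2NEt (1.1 equiv), CH2Cl2, –10 to 0 °C
Reagents that add atoms: chloromethyl methyl ether, COCCl
Why: Williamson-type O-alkylation with one equivalent of electrophile should take the open C4 hydroxyl, because the two phenols are of similar acidity (bromine is ortho to one and meta to the other) whereas the C1 hydroxyl is flanked by Br and OMe and hydrogen-bonded to the methoxy oxygen, and any bis-ether or regioisomer is removed by chromatography.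

**Step 3**
Reactants: 3 2-bromo-6-methoxy-4-(methoxymethoxy)phenol
Product: 4 [2-bromo-6-methoxy-4-(methoxymethoxy)phenoxy]trimethylsilane
Conditions: HMDS, THF, 65 °C; evaporate, use crude
Reagents that add atoms: hexamethyldisilazane, C[Si](C)(C)N[Si](C)(C)C
Why: O-silylation of a phenol with HMDS is driven by loss of ammonia and leaves no salt, so the moisture-sensitive ether can be carried on after simple evaporation.

**Step 4**
Reactants: 4 [2-bromo-6-methoxy-4-(methoxymethoxy)phenoxy]trimethylsilane
Product: 7 tert-butyl[2-methoxy-4-(methoxymethoxy)-6-(trimethylsilyl)phenoxy]dimethylsilane, via aryllithium 5 (not isolated), via lithium phenoxide 6 (not isolated)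
Conditions: n-BuLi (1.05 equiv), THF, –78 to –20 °C; then TBSOTf, –78 to 0 °C
Reagents that add atoms: tert-butyldimethylsilyl trifluoromethanesulfonate, CC(C)(C)[Si](C)(C)OS(=O)(=O)C(F)(F)F; n-butyllithium, [Li]CCCC (lithium of 5 and 6 only)
Why: Bromine–lithium exchange followed by retro-Brook (1,3 O-to-C) silyl migration, driven by the exchange of an aryl anion for a phenoxide, places SiMe3 on the former C–Br carbon, and capping the phenoxide in the same flask as a TBS ether removes the acidic and deactivating OH before the next lithiation.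

**Step 5**
Reactants: 8 4-hydroxyphenylglyoxylic acid
Product: 9 methyl 2-(4-hydroxyphenyl)-2,2-dimethoxyacetate
Conditions: HC(OMe)3, MeOH, cat. H2SO4, reflux
Reagents that add atoms: methanol, CO; trimethyl orthoformate, COC(OC)OC
Why: Fischer esterification and orthoformate-driven ketalisation run together, the ketal-forming oxocarbenium ion being stabilised by the para-hydroxyphenyl group, and the hot acid is used here because the later prenyl ether would not survive it.

**Step 6**
Reactants: 9 methyl 2-(4-hydroxyphenyl)-2,2-dimethoxyacetate; 10 prenyl bromide (1-bromo-3-methylbut-2-ene)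
Product: 11 methyl 2,2-dimethoxy-2-[4-(3-methylbut-2-enyloxy)phenyl]acetate
Conditions: K2CO3, DMF, rt
Reagents that add atoms: none
Why: Williamson ether synthesis by SN2 displacement at the primary allylic bromide proceeds at room temperature under a carbonate base that leaves ester and ketal untouched.

**Step 7**
Reactants: 7 tert-butyl[2-methoxy-4-(methoxymethoxy)-6-(trimethylsilyl)phenoxy]dimethylsilane; 11 methyl 2,2-dimethoxy-2-[4-(3-methylbut-2-enyloxy)phenyl]acetate
Product: 13 1-[3-(tert-butyldimethylsilyloxy)-2-methoxy-6-(methoxymethoxy)-4-(trimethylsilyl)phenyl]-2,2-dimethoxy-2-[4-(3-methylbut-2-enyloxy)phenyl]ethan-1-one, via aryllithium 12 (not isolated)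
Conditions: 7 (1.1 equiv), n-BuLi (1.05 equiv), TMEDA, THF, –20 to 0 °C; then 11 (1.0 equiv), –78 to –20 °C; aq NH4Cl
Reagents that add atoms: n-butyllithium, [Li]CCCC (lithium of 12 only)
Why: Directed ortho-metalation takes the one C–H flanked by the cooperating OMe and OMOM groups (the other ring hydrogen is shielded by SiMe3), and acyl substitution on an α,α-dialkoxy ester, a class known to stop at the ketone, should be clean because the tetrahedral adduct is chelated in the cold and the di-ortho-substituted, α-quaternary ketone is too hindered for a second addition.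

**Step 8**
Reactants: 13 the TBS-protected ketone
Product: 14 1-[3-hydroxy-2-methoxy-6-(methoxymethoxy)-4-(trimethylsilyl)phenyl]-2,2-dimethoxy-2-[4-(3-methylbut-2-enyloxy)phenyl]ethan-1-one
Conditions: TBAF (1.05 equiv), AcOH (1.1 equiv), THF, 0 °C
Reagents that add atoms: none
Why: Fluoride cleavage of a phenolic silyl ether, whose O–Si bond carries a phenoxide leaving group, is far faster than attack on the aryl C–SiMe3 bond, and the acetic acid buffer keeps the medium from becoming basic.

**Step 9**
Reactants: 14 the o-silylphenol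
Product: 15 3-{2,2-dimethoxy-2-[4-(3-methylbut-2-enyloxy)phenyl]acetyl}-2-methoxy-4-(methoxymethoxy)-6-(trimethylsilyl)phenyl trifluoromethanesulfonate
Conditions: Tf2O, pyridine, CH2Cl2, –20 to 0 °C
Reagents that add atoms: trifluoromethanesulfonic anhydride, O=S(=O)(OS(=O)(=O)C(F)(F)F)C(F)(F)F
Why: O-sulfonylation of an o-silylphenol with Tf2O and pyridine is the standard closing step for o-silylaryl triflates, the excess pyridine shields MOM ether, ketal and prenyl ether from acid, and the ketone has no α-hydrogen to enolise.

**Step 10**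
Reactants: 15 the o-silylaryl triflate; 16 3-methylbut-2-enal
Product: 20 1-[5-methoxy-7-(methoxymethoxy)-2,2-dimethyl-2H-chromen-6-yl]-2,2-dimethoxy-2-[4-(3-methylbut-2-enyloxy)phenyl]ethan-1-one, via aryne 17 (not isolated), via benzoxete 18 (not isolated), via ortho-quinone methide 19 (not isolated)
Conditions: dried CsF (3 equiv), 16 (5 equiv), MeCN, rt to 40 °C, slow addition of 15
Reagents that add atoms: none
Why: Fluoride attacks the silicon on C8a and triflate leaves from C4a, which releases the C4a≡C8a aryne 17 under conditions that leave MOM ether, ketal, prenyl ether and the non-enolisable C6 ketone alone. The carbonyl oxygen of 16 adds to C8a and the C4a aryl anion collapses on the carbonyl carbon, a stepwise formal [2+2] addition that gives benzoxete 18, whose strained four-membered ring opens electrocyclically to the ortho-quinone methide 19. The pyran, the only ring that persists, closes from the Z isomer of 19 by thermal oxa-6π electrocyclisation between O1 and the dimethyl-bearing terminus C2, driven by rearomatisation of ring A, and no stereocentre is created. The closest known reaction type is the 2H-chromene synthesis from o-silylaryl triflate-derived arynes and α,β-unsaturated aldehydes, together with the related aryne–formamide [2+2] chemistry that also runs through ortho-quinone methides. The step needs a single orientation across the aryne, and the C5 methoxy secures it, since its inductive pull distorts the aryne so that the remote C8a has the wider internal angle and is the electrophilic carbon, while the developing negative charge sits on C4a next to the C–O bond. Closure at the carbonyl carbon rather than at the β-carbon is favoured by the fully substituted β-position of 16, and excess aldehyde with slow addition of 15 holds back ene reactions of the prenyl group and capture of 19 by a second aryne.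

**Step 11**
Reactants: 20 the MOM- and ketal-protected chromene
Product: 21 ficucaricone C, 1-(7-hydroxy-5-methoxy-2,2-dimethyl-2H-chromen-6-yl)-2-[4-(3-methylbut-2-enyloxy)phenyl]ethane-1,2-dione
Conditions: 1 M aq HCl, THF, 40 °C
Reagents that add atoms: water, O
Why: Acid-catalysed acetal hydrolysis removes both masking groups, the MOM ether being assisted by the ortho carbonyl and the ketal ionising through a para-alkoxybenzyl oxocarbenium ion, while the dilute aqueous medium and mild temperature are chosen to spare the prenyl aryl ether and the chromene, and the freed phenol is tied up by hydrogen bonding to the C6 ketone.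

**Compound list**
1 | 5-bromovanillin | COc1cc(C=O)cc(Br)c1O | starting material
2 | 2-bromo-6-methoxybenzene-1,4-diol | COc1cc(O)cc(Br)c1O | intermediate
3 | 2-bromo-6-methoxy-4-(methoxymethoxy)phenol | COCOc1cc(Br)c(O)c(OC)c1 | intermediate
4 | [2-bromo-6-methoxy-4-(methoxymethoxy)phenoxy]trimethylsilane | COCOc1cc(Br)c(O[Si](C)(C)C)c(OC)c1 | intermediate
5 | [3-methoxy-5-(methoxymethoxy)-2-(trimethylsilyloxy)phenyl]lithium | COCOc1cc([Li])c(O[Si](C)(C)C)c(OC)c1 | intermediate
6 | lithium 2-methoxy-4-(methoxymethoxy)-6-(trimethylsilyl)phenoxide | COCOc1cc([Si](C)(C)C)c([O-])c(OC)c1.[Li+] | intermediate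
7 | tert-butyl[2-methoxy-4-(methoxymethoxy)-6-(trimethylsilyl)phenoxy]dimethylsilane | COCOc1cc([Si](C)(C)C)c(O[Si](C)(C)C(C)(C)C)c(OC)c1 | intermediate
8 | 4-hydroxyphenylglyoxylic acid | O=C(O)C(=O)c1ccc(O)cc1 | starting material
9 | methyl 2-(4-hydroxyphenyl)-2,2-dimethoxyacetate | COC(=O)C(OC)(OC)c1ccc(O)cc1 | intermediate
10 | prenyl bromide | CC(C)=CCBr | starting material
11 | methyl 2,2-dimethoxy-2-[4-(3-methylbut-2-enyloxy)phenyl]acetate | COC(=O)C(OC)(OC)c1ccc(OCC=C(C)C)cc1 | intermediate
12 | [3-(tert-butyldimethylsilyloxy)-2-methoxy-6-(methoxymethoxy)-4-(trimethylsilyl)phenyl]lithium | COCOc1cc([Si](C)(C)C)c(O[Si](C)(C)C(C)(C)C)c(OC)c1[Li] | intermediate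
13 | 1-[3-(tert-butyldimethylsilyloxy)-2-methoxy-6-(methoxymethoxy)-4-(trimethylsilyl)phenyl]-2,2-dimethoxy-2-[4-(3-methylbut-2-enyloxy)phenyl]ethan-1-one | COCOc1cc([Si](C)(C)C)c(O[Si](C)(C)C(C)(C)C)c(OC)c1C(=O)C(OC)(OC)c1ccc(OCC=C(C)C)cc1 | intermediate
14 | 1-[3-hydroxy-2-methoxy-6-(methoxymethoxy)-4-(trimethylsilyl)phenyl]-2,2-dimethoxy-2-[4-(3-methylbut-2-enyloxy)phenyl]ethan-1-one | COCOc1cc([Si](C)(C)C)c(O)c(OC)c1C(=O)C(OC)(OC)c1ccc(OCC=C(C)C)cc1 | intermediate
15 | 3-{2,2-dimethoxy-2-[4-(3-methylbut-2-enyloxy)phenyl]acetyl}-2-methoxy-4-(methoxymethoxy)-6-(trimethylsilyl)phenyl trifluoromethanesulfonate | COCOc1cc([Si](C)(C)C)c(OS(=O)(=O)C(F)(F)F)c(OC)c1C(=O)C(OC)(OC)c1ccc(OCC=C(C)C)cc1 | intermediate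
16 | 3-methylbut-2-enal | CC(C)=CC=O | starting material
17 | C4a≡C8a aryne of the fully substituted ring A | COCOC1=CC#CC(OC)=C1C(=O)C(OC)(OC)c1ccc(OCC=C(C)C)cc1 | intermediate
18 | 2-(2-methylprop-1-enyl)-2H-benzoxete adduct (racemic, transient) | COCOc1cc2OC(C=C(C)C)c2c(OC)c1C(=O)C(OC)(OC)c1ccc(OCC=C(C)C)cc1 | intermediate
19 | (Z)-ortho-quinone methide | O=C1C=C(OCOC)C(C(=O)C(OC)(OC)c2ccc(OCC=C(C)C)cc2)=C(OC)/C1=C/C=C(C)C | intermediate
20 | 1-[5-methoxy-7-(methoxymethoxy)-2,2-dimethyl-2H-chromen-6-yl]-2,2-dimethoxy-2-[4-(3-methylbut-2-enyloxy)phenyl]ethan-1-one | COCOc1cc2OC(C)(C)C=Cc2c(OC)c1C(=O)C(OC)(OC)c1ccc(OCC=C(C)C)cc1 | intermediate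
21 | ficucaricone C | COc1c2c(cc(O)c1C(=O)C(=O)c1ccc(OCC=C(C)C)cc1)OC(C)(C)C=C2 | target

**Total step count:** 11. **Longest linear sequence:** 9 (steps 1–4 and 7–11, from 5-bromovanillin).

**Steps most likely to fail**

**Step 10.**
- What may go wrong: the weakly nucleophilic aldehyde oxygen may be too slow for the crowded, short-lived aryne. Ene reactions with prenyl or prenal methyl groups, fluoride-induced enolisation and self-condensation of the enal, or capture of the quinone methide by a second aryne could then take over.
- Fallback: it sets out from 15 and comes back at 20, and it separates the C–O/C–C bond formation from the pyran closure.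
  - Compound 15 is treated with CsF in dry DMF, which serves as solvent and reactant. Aryne 17 then undergoes the better documented [2+2] addition to the more nucleophilic formamide carbonyl, in the same orientation, to give the 2-(dimethylamino)benzoxete adduct F1.
  - Aqueous work-up hydrolyses this adduct to the 6-hydroxy-2-methoxybenzaldehyde F2.
  - Me2C=CHMgBr (2.2 equiv, THF, –78 to 0 °C) adds to the aldehyde, which is far more accessible than the shielded C6 ketone, and gives the ortho-hydroxy allylic benzylic alcohol F3.
  - Warming F3 in toluene, with a trace of PPTS if needed, dehydrates it to quinone methide 19, which closes to 20.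

**Step 7.**
- What may go wrong: addition of the di-ortho-substituted aryllithium to the neopentyl-like ester carbonyl may be slow. Proton transfer and decay of the aryllithium on warming could then compete with acylation.
- Fallback: it sets out from 11 (with 7) and comes back at 13, and it replaces acyl substitution by addition and oxidation.
  - Compound 11 is reduced with i-Bu2AlH (toluene, –78 °C) to the α,α-dimethoxy aldehyde F4.
  - Aryllithium 12 adds to this much less hindered carbonyl to give the secondary carbinol F5.
  - Dess–Martin periodinane buffered with NaHCO3 oxidises F5 to 13.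

**Step 11.**
- What may go wrong: acid ionisation of the prenyl aryl ether, or hydration or opening of the chromene, may set in before the α-keto ketal is fully hydrolysed. The oxocarbenium ion of that ketal is destabilised by the neighbouring carbonyl.
- Fallback: it sets out from 9 and comes back at 21, and it moves the prenylation to the very end.
  - Compound 9 is protected with MOMCl and i-Pr2NEt as the ring-B MOM ether ester F6.
  - F6 takes the place of 11 in the chemistry of steps 7 to 9, giving in turn the ketone F7, the o-silylphenol F8 and the triflate F9.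
  - F9 with CsF and 16 passes through the corresponding aryne F10, the benzoxete F11 and the ortho-quinone methide F12 to the bis-MOM chromene F13.
  - Acid hydrolysis can now be pushed harder because no prenyl ether is present. It gives the 7,4'-dihydroxy diketone F14.
  - Prenyl bromide 10 (1.0 equiv) with K2CO3 in acetone at rt alkylates only the free, more acidic ring-B phenol, because the C7 hydroxyl is held in a hydrogen bond to the C6 ketone. This gives 21.

**Further compounds**
F1 | step 10 | 2-(dimethylamino)-2H-benzoxete adduct of aryne 17 and DMF (racemic, transient) | COCOc1cc2OC(N(C)C)c2c(OC)c1C(=O)C(OC)(OC)c1ccc(OCC=C(C)C)cc1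
F2 | step 10 | 3-{2,2-dimethoxy-2-[4-(3-methylbut-2-enyloxy)phenyl]acetyl}-6-hydroxy-2-methoxy-4-(methoxymethoxy)benzaldehyde | COCOc1cc(O)c(C=O)c(OC)c1C(=O)C(OC)(OC)c1ccc(OCC=C(C)C)cc1
F3 | step 10 | 1-[4-hydroxy-3-(1-hydroxy-3-methylbut-2-enyl)-2-methoxy-6-(methoxymethoxy)phenyl]-2,2-dimethoxy-2-[4-(3-methylbut-2-enyloxy)phenyl]ethan-1-one (racemic) | COCOc1cc(O)c(C(O)C=C(C)C)c(OC)c1C(=O)C(OC)(OC)c1ccc(OCC=C(C)C)cc1
F4 | step 7 | 2,2-dimethoxy-2-[4-(3-methylbut-2-enyloxy)phenyl]acetaldehyde | O=CC(OC)(OC)c1ccc(OCC=C(C)C)cc1
F5 | step 7 | 1-[3-(tert-butyldimethylsilyloxy)-2-methoxy-6-(methoxymethoxy)-4-(trimethylsilyl)phenyl]-2,2-dimethoxy-2-[4-(3-methylbut-2-enyloxy)phenyl]ethan-1-ol (racemic) | COCOc1cc([Si](C)(C)C)c(O[Si](C)(C)C(C)(C)C)c(OC)c1C(O)C(OC)(OC)c1ccc(OCC=C(C)C)cc1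
F6 | step 11 | methyl 2,2-dimethoxy-2-[4-(methoxymethoxy)phenyl]acetate | COCOc1ccc(cc1)C(OC)(OC)C(=O)OC
F7 | step 11 | 1-[3-(tert-butyldimethylsilyloxy)-2-methoxy-6-(methoxymethoxy)-4-(trimethylsilyl)phenyl]-2,2-dimethoxy-2-[4-(methoxymethoxy)phenyl]ethan-1-one | COCOc1cc([Si](C)(C)C)c(O[Si](C)(C)C(C)(C)C)c(OC)c1C(=O)C(OC)(OC)c1ccc(OCOC)cc1
F8 | step 11 | 1-[3-hydroxy-2-methoxy-6-(methoxymethoxy)-4-(trimethylsilyl)phenyl]-2,2-dimethoxy-2-[4-(methoxymethoxy)phenyl]ethan-1-one | COCOc1cc([Si](C)(C)C)c(O)c(OC)c1C(=O)C(OC)(OC)c1ccc(OCOC)cc1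
F9 | step 11 | 3-{2,2-dimethoxy-2-[4-(methoxymethoxy)phenyl]acetyl}-2-methoxy-4-(methoxymethoxy)-6-(trimethylsilyl)phenyl trifluoromethanesulfonate | COCOc1cc([Si](C)(C)C)c(OS(=O)(=O)C(F)(F)F)c(OC)c1C(=O)C(OC)(OC)c1ccc(OCOC)cc1
F10 | step 11 | C4a≡C8a aryne of the ring-B MOM series (transient) | COCOC1=CC#CC(OC)=C1C(=O)C(OC)(OC)c1ccc(OCOC)cc1
F11 | step 11 | 2-(2-methylprop-1-enyl)-2H-benzoxete of the ring-B MOM series (racemic, transient) | COCOc1cc2OC(C=C(C)C)c2c(OC)c1C(=O)C(OC)(OC)c1ccc(OCOC)cc1
F12 | step 11 | (Z)-ortho-quinone methide of the ring-B MOM series (transient) | O=C1C=C(OCOC)C(C(=O)C(OC)(OC)c2ccc(OCOC)cc2)=C(OC)/C1=C/C=C(C)C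
F13 | step 11 | 1-[5-methoxy-7-(methoxymethoxy)-2,2-dimethyl-2H-chromen-6-yl]-2,2-dimethoxy-2-[4-(methoxymethoxy)phenyl]ethan-1-one | COCOc1cc2OC(C)(C)C=Cc2c(OC)c1C(=O)C(OC)(OC)c1ccc(OCOC)cc1
F14 | step 11 | 1-(7-hydroxy-5-methoxy-2,2-dimethyl-2H-chromen-6-yl)-2-(4-hydroxyphenyl)ethane-1,2-dione | COc1c2c(cc(O)c1C(=O)C(=O)c1ccc(O)cc1)OC(C)(C)C=C2
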